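**Retrosynthetic overview**
1. Target 24 ⇐ desilylation of 23 ⇐ Stille union at the C15–C15' sp2–sp2 single bond of ring-B iodide 21 and ring-A stannane 22.
2. 21 and 22 ⇐ one C20 stannane 20 (Sn→I exchange gives 21; dehydration of the C5 carbinol turns ring B into ring A and gives 22).
3. 20 ⇐ Horner–Wadsworth–Emmons (HWE) at C10=C11 of dienal 14 with stannyl dienylphosphonate 18 (from enynol 15).
4. 14 ⇐ methyl addition and allylic oxidation ⇐ enone 12 ⇐ gold-catalysed ring expansion of 1-alkynylcyclopentanol 11 (five- to six-membered ring; forms C1–C6 and the 6E alkene).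
5. 11 ⇐ Sonogashira of 7 with 10; 7 ⇐ ketone 5 ⇐ asymmetric β-borylation of enone 2 ⇐ 2,2-dimethylcyclopentanone 1. Ring order: the cyclopentane of 1 is expanded once to the six-membered ring (ring B); ring A is the same ring after dehydration; no other ring is formed.

Assumption: locants follow carotenoid numbering within each C20 half (ring C1–C6, chain C7–C15); ring A is the cyclohexene end with one OH, ring B the end with the tertiary C5 alcohol.
Assumption: the QuinoxP* antipode that gives the (4S)-boronate is used in step 2, and the configuration is confirmed on 4 before going on.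

**Route**

Step 1
Reactants: 1 2,2-dimethylcyclopentan-1-one
Product: 2 5,5-dimethylcyclopent-2-en-1-one
Conditions: IBX (1.5 equiv), DMSO/toluene 1:2, 70 °C
Reagents that add atoms: none
Why: IBX dehydrogenation of a ketone (Nicolaou desaturation) can only occur on the one side that carries α-hydrogens, so a single enone forms and no stereocentre is involved.

Step 2
Reactants: 2 5,5-dimethylcyclopent-2-en-1-one
Product: 4 (4S)-4-hydroxy-2,2-dimethylcyclopentan-1-one, via pinacol boronate 3 (not isolated)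
Conditions: B2pin2 (1.1 equiv), CuCl (3 mol%), NaOtBu (5 mol%), QuinoxP* (3.3 mol%), MeOH (2 equiv), THF, 0 °C → rt; then NaBO3·4H2O, THF/H2O, rt
Reagents that add atoms: bis(pinacolato)diboron, CC1(C)OB(OC1(C)C)B1OC(C)(C)C(C)(C)O1 (boron of 3); sodium perborate, [Na+].[Na+].O[B-]1(O)OO[B-](O)(O)OO1 (hydroxyl oxygen of 4)
Why: Copper-catalysed enantioselective conjugate borylation delivers Bpin to the β-carbon on the enone face chosen by the chiral bisphosphine, and stereoretentive C–B oxidation then gives the (4S)-alcohol, the future C3 of both rings.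

Step 3
Reactants: 4 (4S)-4-hydroxy-2,2-dimethylcyclopentan-1-one
Product: 5 (4S)-4-[(tert-butyldimethylsilyl)oxy]-2,2-dimethylcyclopentan-1-one
Conditions: TBSCl (1.2 equiv), imidazole (2.5 equiv), DMF, rt
Reagents that add atoms: tert-butyldimethylsilyl chloride, CC(C)(C)[Si](C)(C)Cl
Why: Standard silyl ether formation under mild base leaves the β-oxygenated ketone intact and the stereocentre untouched.

Step 4
Reactants: 5 (4S)-4-[(tert-butyldimethylsilyl)oxy]-2,2-dimethylcyclopentan-1-one; 6 ethynylmagnesium bromide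
Product: 7 (1S,4S)-4-[(tert-butyldimethylsilyl)oxy]-1-ethynyl-2,2-dimethylcyclopentan-1-ol (major C1 epimer; the minor epimer is carried along)
Conditions: HC≡CMgBr (1.5 equiv), LaCl3·2LiCl (30 mol%), THF, −20 → 0 °C; aq NH4Cl
Reagents that add atoms: none
Why: Grignard 1,2-addition to the hindered ketone, with the lanthanum salt suppressing enolisation and β-elimination, occurs mainly anti to the silyloxy group, and the C1 configuration is irrelevant because C1 becomes the carbonyl carbon in step 7.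

Step 5
Reactants: 8 prop-2-yn-1-ol
Product: 10 (2E)-3-iodo-2-methylprop-2-en-1-ol, via vinylalane 9 (not isolated)
Conditions: AlMe3 (3 equiv), (C5H5)2ZrCl2 (25 mol%), CH2Cl2, 0 °C → rt; then I2, THF, −30 → 0 °C
Reagents that add atoms: trimethylaluminium, C[Al](C)C; iodine, II
Why: Negishi zirconium-catalysed carboalumination adds methyl and aluminium syn across the alkyne with methyl on the internal carbon, and iodinolysis with retention gives the (E)-iodide.

Step 6
Reactants: 7 (1S,4S)-4-[(tert-butyldimethylsilyl)oxy]-1-ethynyl-2,2-dimethylcyclopentan-1-ol; 10 (2E)-3-iodo-2-methylprop-2-en-1-ol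
Product: 11 (2E)-5-[(1S,4S)-4-[(tert-butyldimethylsilyl)oxy]-1-hydroxy-2,2-dimethylcyclopentyl]-2-methylpent-2-en-4-yn-1-ol
Conditions: Pd(PPh3)2Cl2 (2 mol%), CuI (4 mol%), Et3N, THF, rt
Reagents that add atoms: none
Why: Sonogashira coupling proceeds with retention of the vinyl iodide geometry and tolerates both free hydroxyl groups.

Step 7
Reactants: 11 (2E)-5-[(1S,4S)-4-[(tert-butyldimethylsilyl)oxy]-1-hydroxy-2,2-dimethylcyclopentyl]-2-methylpent-2-en-4-yn-1-ol
Product: 12 (2E,5S)-5-[(tert-butyldimethylsilyl)oxy]-2-[(2E)-4-hydroxy-3-methylbut-2-en-1-ylidene]-3,3-dimethylcyclohexan-1-one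
Conditions: LAuCl (5 mol%), AgNTf2 (5 mol%), L = 2-[di(1-adamantyl)phosphino]-3'-(pyrrolidine-1-carbonyl)biphenyl, ClCH2CH2Cl, 4 Å sieves, 40–60 °C, dark
Reagents that add atoms: none
Why: Proposed new method: cationic monovalent gold π-activates the alkyne and the more substituted ring bond (the quaternary carbon) migrates from the carbinol carbon to the proximal alkyne carbon anti to gold in a semipinacol-type 1,2-alkyl shift, while the ligand's pendant amide acts as a general base on the carbinol O–H (making the unstrained cyclopentanol a strong enough donor) and then returns the proton to the vinyl–gold bond with retention; this builds the six-membered ring and the C1–C6 bond and, because migrating carbon and gold end up anti, places the dienyl chain cis to the gem-dimethyl carbon (the required 6E alkene), the closest known reaction being the monovalent-gold-catalysed ring expansion of 1-alkynylcyclopropanols and 1-alkynylcyclobutanols to (E)-2-alkylidenecycloalkanones, which relies on strain release and is not known for cyclopentanols, the driving force here being alkynol-to-enone isomerisation plus relief of the congestion between the carbinol carbon and the adjacent quaternary carbon.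

Step 8
Reactants: 12 (2E,5S)-5-[(tert-butyldimethylsilyl)oxy]-2-[(2E)-4-hydroxy-3-methylbut-2-en-1-ylidene]-3,3-dimethylcyclohexan-1-one
Product: 13 (1R,2E,5S)-5-[(tert-butyldimethylsilyl)oxy]-2-[(2E)-4-hydroxy-3-methylbut-2-en-1-ylidene]-1,3,3-trimethylcyclohexan-1-ol
Conditions: MeLi (3.5 equiv), CeCl3 (3.5 equiv), THF, −78 °C; aq NH4Cl
Reagents that add atoms: methyllithium, [Li]C
Why: Organocerium 1,2-addition (Imamoto conditions, no enolisation or conjugate addition) occurs by equatorial attack because the axial methyl of the gem-dimethyl carbon blocks the axial trajectory, as in 3,3,5-trimethylcyclohexanone, so the new OH is axial and trans to the equatorial silyloxy group, which is the (5R) carbinol of ring B.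

Step 9
Reactants: 13 (1R,2E,5S)-5-[(tert-butyldimethylsilyl)oxy]-2-[(2E)-4-hydroxy-3-methylbut-2-en-1-ylidene]-1,3,3-trimethylcyclohexan-1-ol
Product: 14 (2E,4E)-4-[(2R,4S)-4-[(tert-butyldimethylsilyl)oxy]-2-hydroxy-2,6,6-trimethylcyclohexylidene]-2-methylbut-2-enal
Conditions: MnO2 (15 equiv), CH2Cl2, rt
Reagents that add atoms: none
Why: Allylic oxidation with MnO2 converts only the primary allylic alcohol into the dienal, since the tertiary alcohol cannot be oxidised and the silyl ether is inert.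

Step 10
Reactants: 15 (2E)-3-methylpent-2-en-4-yn-1-ol
Product: 16 (2E,4E)-3-methyl-5-(tributylstannyl)penta-2,4-dien-1-ol
Conditions: Bu3SnH (1.1 equiv), Pd(PPh3)2Cl2 (2 mol%), THF, 0 °C
Reagents that add atoms: tributyltin hydride, CCCC[SnH](CCCC)CCCC
Why: Palladium-catalysed hydrostannylation adds H and Sn syn across the terminal alkyne with tin on the terminal carbon, giving the (E)-vinylstannane, and the minor internal regioisomer is removed by chromatography.

Step 11
Reactants: 16 (2E,4E)-3-methyl-5-(tributylstannyl)penta-2,4-dien-1-ol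
Product: 17 tributyl[(1E,3E)-5-bromo-3-methylpenta-1,3-dien-1-yl]stannane
Conditions: CBr4 (1.3 equiv), PPh3 (1.3 equiv), 2,6-lutidine, CH2Cl2, −20 → 0 °C
Reagents that add atoms: carbon tetrabromide, BrC(Br)(Br)Br
Why: Appel bromination converts the primary allylic alcohol into the bromide under neutral conditions that spare the vinylstannane and the alkene geometry.

Step 12
Reactants: 17 tributyl[(1E,3E)-5-bromo-3-methylpenta-1,3-dien-1-yl]stannane
Product: 18 diethyl [(2E,4E)-3-methyl-5-(tributylstannyl)penta-2,4-dien-1-yl]phosphonate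
Conditions: P(OEt)3 (5 equiv), neat, 90 °C
Reagents that add atoms: triethyl phosphite, CCOP(OCC)OCC
Why: Michaelis–Arbuzov reaction of the primary allylic bromide gives the phosphonate without touching the C–Sn bond.

Step 13
Reactants: 14 (2E,4E)-4-[(2R,4S)-4-[(tert-butyldimethylsilyl)oxy]-2-hydroxy-2,6,6-trimethylcyclohexylidene]-2-methylbut-2-enal; 18 diethyl [(2E,4E)-3-methyl-5-(tributylstannyl)penta-2,4-dien-1-yl]phosphonate
Product: 20 (1R,2E,5S)-5-[(tert-butyldimethylsilyl)oxy]-2-[(2E,4E,6E,8E)-3,7-dimethyl-9-(tributylstannyl)nona-2,4,6,8-tetraen-1-ylidene]-1,3,3-trimethylcyclohexan-1-ol (ring-B C20 stannane), via phosphonate sodium salt 19 (not isolated)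
Conditions: 18 (1.5 equiv), NaN(SiMe3)2 (1.45 equiv), THF, −78 °C; then 14, −78 → 0 °C
Reagents that add atoms: sodium bis(trimethylsilyl)amide, [Na+].C[Si](C)(C)[N-][Si](C)(C)C (sodium of 19 only)
Why: HWE olefination of the enal with the allylic phosphonate anion forms the C10=C11 bond E-selectively, and the tertiary alcohol, silyl ether and vinylstannane are inert to the base at low temperature.

Step 14
Reactants: 20 ring-B C20 stannane
Product: 21 (1R,2E,5S)-5-[(tert-butyldimethylsilyl)oxy]-2-[(2E,4E,6E,8E)-9-iodo-3,7-dimethylnona-2,4,6,8-tetraen-1-ylidene]-1,3,3-trimethylcyclohexan-1-ol (ring-B C20 iodide)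
Conditions: I2 (1.05 equiv), CH2Cl2, −78 → 0 °C, dark; aq Na2S2O3
Reagents that add atoms: iodine, II
Why: Iododestannylation is an ipso substitution with retention of the (E)-geometry and is much faster than iodine addition to the polyene at low temperature.

Step 15
Reactants: 20 ring-B C20 stannane
Product: 22 tert-butyl(dimethyl){[(1S,4E)-4-[(2E,4E,6E,8E)-3,7-dimethyl-9-(tributylstannyl)nona-2,4,6,8-tetraen-1-ylidene]-3,5,5-trimethylcyclohex-2-en-1-yl]oxy}silane (ring-A C20 stannane)
Conditions: Ph2S[OC(CF3)2Ph]2 (Martin sulfurane, 1.3 equiv), CH2Cl2, −20 → 0 °C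
Reagents that add atoms: none
Why: Martin sulfurane dehydration of the axial tertiary allylic alcohol removes the anti-periplanar axial hydrogen at C4 and gives the endocyclic C4=C5 alkene in conjugation with the polyene under non-acidic conditions, leaving the C3 stereocentre, silyl ether and stannane untouched.

Step 16
Reactants: 21 ring-B C20 iodide; 22 ring-A C20 stannane
Product: 23 3,3'-bis-O-(tert-butyldimethylsilyl) ether of the target (C40 retro-carotenoid with free C5 tertiary OH in ring B)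
Conditions: Pd2(dba)3·CHCl3 (5 mol%), AsPh3 (40 mol%), NMP, 25 °C, degassed, dark
Reagents that add atoms: none
Why: Stille coupling on zerovalent palladium joins the two sp2 carbons C15 and C15' with retention of both alkene geometries, completing the all-E retro-polyene.

Step 17
Reactants: 23 bis-silyl ether
Product: 24 target CNP0269135.2, (3S,3'S,5'R,6E,6'E)-4,5'-retro-β,β-carotene-3,3',5'-triol (all-E chain; ring A 3S, ring B 3S,5R)
Conditions: Bu4NF (5 equiv), THF, 0 → 25 °C, argon, dark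
Reagents that add atoms: none
Why: Fluoride desilylation frees both secondary alcohols under non-acidic conditions, which the acid-labile allylic alcohol of ring A and the polyene tolerate, and no stereocentre is touched.

**Compound list**
1 | 2,2-dimethylcyclopentan-1-one | CC1(C)CCCC1=O | starting material
2 | 5,5-dimethylcyclopent-2-en-1-one | CC1(C)CC=CC1=O | intermediate
3 | (4S)-2,2-dimethyl-4-(4,4,5,5-tetramethyl-1,3,2-dioxaborolan-2-yl)cyclopentan-1-one | O=C1C[C@@H](B2OC(C)(C)C(C)(C)O2)CC1(C)C | intermediate (not isolated)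
4 | (4S)-4-hydroxy-2,2-dimethylcyclopentan-1-one | O=C1C[C@@H](O)CC1(C)C | intermediate
5 | (4S)-4-[(tert-butyldimethylsilyl)oxy]-2,2-dimethylcyclopentan-1-one | O=C1C[C@@H](O[Si](C)(C)C(C)(C)C)CC1(C)C | intermediate
6 | ethynylmagnesium bromide | C#C[Mg]Br | starting material
7 | (1S,4S)-4-[(tert-butyldimethylsilyl)oxy]-1-ethynyl-2,2-dimethylcyclopentan-1-ol (major C1 epimer) | C#C[C@]1(O)C[C@@H](O[Si](C)(C)C(C)(C)C)CC1(C)C | intermediate
8 | prop-2-yn-1-ol | C#CCO | starting material
9 | [(1E)-3-(dimethylalumanyloxy)-2-methylprop-1-en-1-yl]dimethylalumane (vinylalane) | C[Al](C)OC/C(C)=C/[Al](C)C | intermediate (not isolated)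
10 | (2E)-3-iodo-2-methylprop-2-en-1-ol | OC/C(C)=C/I | intermediate
11 | (2E)-5-[(1S,4S)-4-[(tert-butyldimethylsilyl)oxy]-1-hydroxy-2,2-dimethylcyclopentyl]-2-methylpent-2-en-4-yn-1-ol | OC/C(C)=C/C#C[C@]1(O)C[C@@H](O[Si](C)(C)C(C)(C)C)CC1(C)C | intermediate
12 | (2E,5S)-5-[(tert-butyldimethylsilyl)oxy]-2-[(2E)-4-hydroxy-3-methylbut-2-en-1-ylidene]-3,3-dimethylcyclohexan-1-one | O=C1C[C@@H](O[Si](C)(C)C(C)(C)C)CC(C)(C)\C1=C/C=C(C)/CO | intermediate
13 | (1R,2E,5S)-5-[(tert-butyldimethylsilyl)oxy]-2-[(2E)-4-hydroxy-3-methylbut-2-en-1-ylidene]-1,3,3-trimethylcyclohexan-1-ol | OC/C(C)=C/C=C1\C(C)(C)C[C@H](O[Si](C)(C)C(C)(C)C)C[C@@]1(C)O | intermediate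
14 | (2E,4E)-4-[(2R,4S)-4-[(tert-butyldimethylsilyl)oxy]-2-hydroxy-2,6,6-trimethylcyclohexylidene]-2-methylbut-2-enal | O=C/C(C)=C/C=C1\C(C)(C)C[C@H](O[Si](C)(C)C(C)(C)C)C[C@@]1(C)O | intermediate
15 | (2E)-3-methylpent-2-en-4-yn-1-ol | OC/C=C(C)/C#C | starting material
16 | (2E,4E)-3-methyl-5-(tributylstannyl)penta-2,4-dien-1-ol | OC/C=C(C)/C=C/[Sn](CCCC)(CCCC)CCCC | intermediate
17 | tributyl[(1E,3E)-5-bromo-3-methylpenta-1,3-dien-1-yl]stannane | BrC/C=C(C)/C=C/[Sn](CCCC)(CCCC)CCCC | intermediate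
18 | diethyl [(2E,4E)-3-methyl-5-(tributylstannyl)penta-2,4-dien-1-yl]phosphonate | CCOP(=O)(OCC)C/C=C(C)/C=C/[Sn](CCCC)(CCCC)CCCC | intermediate
19 | sodium salt of 18 (phosphonate α-carbanion) | [Na+].CCOP(=O)(OCC)[CH-]/C=C(C)/C=C/[Sn](CCCC)(CCCC)CCCC | intermediate (not isolated)
20 | (1R,2E,5S)-5-[(tert-butyldimethylsilyl)oxy]-2-[(2E,4E,6E,8E)-3,7-dimethyl-9-(tributylstannyl)nona-2,4,6,8-tetraen-1-ylidene]-1,3,3-trimethylcyclohexan-1-ol (ring-B C20 stannane) | CCCC[Sn](CCCC)(CCCC)/C=C/C(C)=C/C=C/C(C)=C/C=C1\C(C)(C)C[C@H](O[Si](C)(C)C(C)(C)C)C[C@@]1(C)O | intermediate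
21 | (1R,2E,5S)-5-[(tert-butyldimethylsilyl)oxy]-2-[(2E,4E,6E,8E)-9-iodo-3,7-dimethylnona-2,4,6,8-tetraen-1-ylidene]-1,3,3-trimethylcyclohexan-1-ol (ring-B C20 iodide) | I/C=C/C(C)=C/C=C/C(C)=C/C=C1\C(C)(C)C[C@H](O[Si](C)(C)C(C)(C)C)C[C@@]1(C)O | intermediate
22 | tert-butyl(dimethyl){[(1S,4E)-4-[(2E,4E,6E,8E)-3,7-dimethyl-9-(tributylstannyl)nona-2,4,6,8-tetraen-1-ylidene]-3,5,5-trimethylcyclohex-2-en-1-yl]oxy}silane (ring-A C20 stannane) | CC1=C[C@@H](O[Si](C)(C)C(C)(C)C)CC(C)(C)\C1=C/C=C(C)/C=C/C=C(C)/C=C/[Sn](CCCC)(CCCC)CCCC | intermediate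
23 | 3,3'-bis-O-(tert-butyldimethylsilyl) ether of the target | CC1=C[C@@H](O[Si](C)(C)C(C)(C)C)CC(C)(C)\C1=C/C=C(C)/C=C/C=C(C)/C=C/C=C/C(C)=C/C=C/C(C)=C/C=C1\C(C)(C)C[C@H](O[Si](C)(C)C(C)(C)C)C[C@@]1(C)O | intermediate
24 | CNP0269135.2, (3S,3'S,5'R,6E,6'E)-4,5'-retro-β,β-carotene-3,3',5'-triol | CC1=C[C@@H](O)CC(C)(C)\C1=C/C=C(C)/C=C/C=C(C)/C=C/C=C/C(C)=C/C=C/C(C)=C/C=C1\C(C)(C)C[C@H](O)C[C@@]1(C)O | target

**Step count and risks**
Total: 17 steps. Longest linear sequence: 12 steps (1 → 2 → 4 → 5 → 7 → 11 → 12 → 13 → 14 → 20 → 21 or 22 → 23 → 24).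

The three steps most likely to fail:

Step 7 (new gold-catalysed ring expansion). Risks are no migration from the unstrained ring, Meyer–Schuster-type side products, or loss of alkene geometry. The fallback closes ring B by ketyl–alkyne cyclisation, a known reaction class; it sets out from enone 2 and comes back at diol 13. Nucleophilic epoxidation of 2 (H2O2, NaOH, MeOH, 0 °C) gives 3,3-dimethyl-6-oxabicyclo[3.1.0]hexan-2-one F1. Condensation with TsNHNH2 (AcOH/CH2Cl2, −20 °C → rt) gives the epoxy tosylhydrazone F2, which fragments in the flask (Eschenmoser–Tanabe) to 3,3-dimethylpent-4-ynal F3. L-Proline-catalysed aldol addition of acetone gives (4S)-4-hydroxy-6,6-dimethyloct-7-yn-2-one F4, and silylation (TBSCl, imidazole) gives (4S)-4-[(tert-butyldimethylsilyl)oxy]-6,6-dimethyloct-7-yn-2-one F5. Sonogashira coupling with iodide 10 gives (4S,9E)-4-[(tert-butyldimethylsilyl)oxy]-11-hydroxy-6,6,10-trimethylundec-9-en-7-yn-2-one F6. SmI2 (THF/HMPA, t-BuOH, −78 → 0 °C) then effects 6-exo-dig ketyl–alkyne cyclisation to 13; C5 epimers and C6=C7 isomers are separated by chromatography.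

Step 15 (dehydration). Risks are exocyclic methylene formation or over-elimination. The fallback fixes the alkene position through an enol triflate; it sets out from enone 12 and comes back at stannane 22. MnO2 oxidation of 12 gives (2E,4E)-4-[(4S)-4-[(tert-butyldimethylsilyl)oxy]-2,2-dimethyl-6-oxocyclohexylidene]-2-methylbut-2-enal F7. HWE olefination with phosphonate anion 19 gives (2E,5S)-5-[(tert-butyldimethylsilyl)oxy]-3,3-dimethyl-2-[(2E,4E,6E,8E)-3,7-dimethyl-9-(tributylstannyl)nona-2,4,6,8-tetraen-1-ylidene]cyclohexan-1-one F8. Kinetic enolisation (KN(SiMe3)2, THF, −78 °C; only C4 carries α-hydrogens) and trapping with PhNTf2 gives the dienyl triflate (3S,6E)-3-[(tert-butyldimethylsilyl)oxy]-5,5-dimethyl-6-[(2E,4E,6E,8E)-3,7-dimethyl-9-(tributylstannyl)nona-2,4,6,8-tetraen-1-ylidene]cyclohex-1-en-1-yl trifluoromethanesulfonate F9. Iron-catalysed cross-coupling with MeMgBr (Fe(acac)3 5 mol%, THF/NMP, −30 °C; the vinylstannane is inert) installs the C5 methyl and gives 22.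

Step 14 (iododestannylation on the tetraene). Risks are iodine-induced E/Z isomerisation or ionisation of the tertiary allylic alcohol. The fallback moves the tin–iodine exchange to the small phosphonate; it sets out from phosphonate 18 (with aldehyde 14) and comes back at iodide 21. Treatment of 18 with I2 (CH2Cl2, 0 °C) gives diethyl [(2E,4E)-5-iodo-3-methylpenta-2,4-dien-1-yl]phosphonate F10. Deprotonation (NaN(SiMe3)2, THF, −78 °C) gives its sodium salt F11, and HWE olefination with 14 gives 21 directly.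

**Further compounds**
F1 | step 7 | 3,3-dimethyl-6-oxabicyclo[3.1.0]hexan-2-one (racemic) | CC1(C)CC2OC2C1=O
F2 | step 7 | N'-(3,3-dimethyl-6-oxabicyclo[3.1.0]hexan-2-ylidene)-4-methylbenzenesulfonohydrazide | CC1(C)CC2OC2C1=NNS(=O)(=O)c1ccc(C)cc1
F3 | step 7 | 3,3-dimethylpent-4-ynal | C#CC(C)(C)CC=O
F4 | step 7 | (4S)-4-hydroxy-6,6-dimethyloct-7-yn-2-one | CC(=O)C[C@@H](O)CC(C)(C)C#C
F5 | step 7 | (4S)-4-[(tert-butyldimethylsilyl)oxy]-6,6-dimethyloct-7-yn-2-one | CC(=O)C[C@@H](O[Si](C)(C)C(C)(C)C)CC(C)(C)C#C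
F6 | step 7 | (4S,9E)-4-[(tert-butyldimethylsilyl)oxy]-11-hydroxy-6,6,10-trimethylundec-9-en-7-yn-2-one | CC(=O)C[C@@H](O[Si](C)(C)C(C)(C)C)CC(C)(C)C#C/C=C(C)/CO
F7 | step 15 | (2E,4E)-4-[(4S)-4-[(tert-butyldimethylsilyl)oxy]-2,2-dimethyl-6-oxocyclohexylidene]-2-methylbut-2-enal | O=C1C[C@@H](O[Si](C)(C)C(C)(C)C)CC(C)(C)\C1=C/C=C(C)/C=O
F8 | step 15 | (2E,5S)-5-[(tert-butyldimethylsilyl)oxy]-3,3-dimethyl-2-[(2E,4E,6E,8E)-3,7-dimethyl-9-(tributylstannyl)nona-2,4,6,8-tetraen-1-ylidene]cyclohexan-1-one | O=C1C[C@@H](O[Si](C)(C)C(C)(C)C)CC(C)(C)\C1=C/C=C(C)/C=C/C=C(C)/C=C/[Sn](CCCC)(CCCC)CCCC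
F9 | step 15 | (3S,6E)-3-[(tert-butyldimethylsilyl)oxy]-5,5-dimethyl-6-[(2E,4E,6E,8E)-3,7-dimethyl-9-(tributylstannyl)nona-2,4,6,8-tetraen-1-ylidene]cyclohex-1-en-1-yl trifluoromethanesulfonate | O=S(=O)(OC1=C[C@@H](O[Si](C)(C)C(C)(C)C)CC(C)(C)\C1=C/C=C(C)/C=C/C=C(C)/C=C/[Sn](CCCC)(CCCC)CCCC)C(F)(F)F
F10 | step 14 | diethyl [(2E,4E)-5-iodo-3-methylpenta-2,4-dien-1-yl]phosphonate | CCOP(=O)(OCC)C/C=C(C)/C=C/I
F11 | step 14 | sodium salt of F10 (phosphonate α-carbanion) | [Na+].CCOP(=O)(OCC)[CH-]/C=C(C)/C=C/I
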